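# Proposed total synthesis of CNP0130950.0 (ring B built by Danheiser benzannulation on a ring A ynol ether)

## Structural features

The target (26) is a diaryl ether: two benzene rings joined by one oxygen between A2 and B6, with ring A counted from the carbon bearing CO2Me (A1) and ring B from the carbon bearing CO2H (B1). It has no stereocentre and no configurationally stable axis, so no stereochemical relationship has to be set. Ring A is pentasubstituted in an unbroken run (A1 CO2Me, A2 O-aryl, A3 OMe, A4 Cl, A5 OH; hydrogen only at A6). Ring B carries CO2H at B1 between the phenol at B2 and the ether oxygen at B6, and a methyl group at B4, meta to both oxygens. The fragile features are the two carboxyl groups at different levels (ester on ring A, free acid on ring B), the aryl chloride, which excludes hydrogenolysis, and two free phenols on electron-rich rings. The real difficulty is the ether bond: its oxygen is flanked by CO2Me and OMe on ring A and by CO2H on ring B, so joining two finished rings would mean bringing a hindered, chelated salicylate phenol onto a hindered arene. The key step avoids this by exploiting the B1/B2/B6 triad with the B4 methyl: the ring A oxygen is first attached to a linear sp carbon, and ring B is then grown from a 3-methylcyclobutenone (B2, B3, B4, B5 and the methyl) and that alkynyl ether (B6 and B1).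

## Logic of the disconnections

26 ⇒ 25. The O–CH2 bond of the acetal on the A5 oxygen is cut last. The A5 phenol must be masked whenever ring A meets copper, base or ketenes, and an acetal survives all of these. It then leaves under aqueous acid, which touches neither the ester nor the aryl chloride. The forward step only has to cleave the acetal faster than it hydrolyses the ester.

25 ⇒ 24 ⇒ 23 ⇒ 22. The B1 carboxyl is traced back through aldehyde 24 and alcohol 23 to silyl ether 22 (C–O and C–H changes at one carbon). The reason is electronic: the ring-forming step needs an electron-rich alkyne, so this carbon must enter at the alcohol level. A silyl ether is used, not an ester, because an acyloxy group on an ortho-hydroxybenzyl carbon would be expelled as a quinone methide under base. The forward demand is a stepwise oxidation that tolerates the free B2 phenol.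

22 ⇒ 12 + 17. This is the strategic cut, through B1–B2 and B5–B6. It removes ring B entirely and leaves a four-carbon ketone and an alkyne. The forward step must add with one orientation only, and 12 must survive heating to about 110 °C.

12 ⇒ 8 + 10 (through 11). The O–C(sp) bond is cut. The hindered oxygen of 8 then only has to meet an unhindered vinylic carbon of 10 under copper catalysis. The elimination that turns 11 into 12 must spare the methyl ester, so a hindered silylamide is used and not an alkoxide.

10 ⇒ 9. The C=C bond is cut; a dibromoolefination of the aldehyde supplies it in one step.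

17 ⇒ 16 ⇒ 13 + 14 (through 15). Two ring C–C bonds are cut by a ketene–alkyne [2+2] addition, followed by removal of both chlorines. The polarity of the terminal alkyne places the methyl group at C3.

8 ⇒ 6 (through 7). The A2–O bond is traced to an A2–CHO bond by an oxidative aryl migration. This avoids any direct hydroxylation between an ester and a methoxy group. The forward step needs aryl migration to beat hydrogen migration.

6 ⇒ 5 ⇒ 4. The O–CH3 bond at A3 and the O–CH2 bond at A5 are cut in turn. In 4 the A5 hydroxyl is para to the formyl group and free, while the A3 hydroxyl is chelated to it, so the two can be told apart without a statistical step.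

4 ⇒ 2 ⇒ 1 (through 3). The A2–CHO bond and the ester O–CH3 bond are cut. In 2 the only free ring positions are equivalent, so formylation itself breaks the symmetry. The chlorine and both oxygens are already in place in 1.

## Other disconnections considered

Alternative 1: Ring B is cut at B4–B5 and B1–B6, leading to the 2-pyrone A2 (tert-butyl ester at C3, pivaloyloxy at C4, methyl at C6) and the terminal ring A ethynyl ether A3. In the forward direction A2 and A3 would undergo a [4+2] cycloaddition, and the bridged lactone would lose carbon dioxide to give A1.
- In favour: the B1 carbon arrives as a carboxylate, so the desilylation and both oxidations of the chosen plan disappear; on this point the alternative is better.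
- Equal points: regiocontrol rests on the same ynol ether polarisation (terminal carbon to the electrophilic C6 of the pyrone), and the hindered oxygen is again placed on an sp carbon first.
- Against: A3 is a terminal ynol ether, less stable and harder to reach than the internal ynol ether 12. The acyloxy group at C4 of A2 donates into the diene and weakens the inverse electron demand the cycloaddition needs. The oxygen-bearing alkyne carbon must bond to the fully substituted C3. A2 needs its own sequence, and a phenolic pivalate must later be removed beside a methyl ester.
- Comparison: mechanistically it is one cycloaddition and one cycloreversion, simpler than the four-event cascade chosen. The chosen plan, however, pairs the ynol ether with a strongly electrophilic ketene carbon, a better electronic match. The roughly three steps saved after ring formation are spent on A2 and A3, so overall step economy is about equal.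

Alternative 2: Ring A is the ring made. The cut at A1–A2 and A5–A6 leads to diene A5, which already carries the ether oxygen of a complete ring B on its terminus, and to the nitroacrylate A6. The forward step is a Diels–Alder reaction; the adduct would aromatise by loss of nitrous acid and methanol to give phenol A4.
- In favour: the hindered ether is never made by coupling, which is equal to the chosen plan on the central steric problem. All five ring A substituents arrive in one step under the direction of the nitro group. A4 has the A5 phenol free and the methyl ester in place, so one acid treatment would finish; this end game is better than the four steps of the chosen plan.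
- Against: A5 is a chlorinated, fourfold heteroatom-substituted silyl ketene acetal. Its preparation from an unsaturated ester precursor, its double-bond geometry and its moisture sensitivity are all open, and the chlorine lowers its nucleophilicity. More seriously, in the cycloadduct the aryloxy group at A2 is β to the acidic hydrogen at A1, so loss of the ring B phenoxide competes with loss of nitrite and would destroy the ether bond.
- Comparison: structurally it builds the more substituted ring and is more convergent on paper; the chosen plan builds the simpler ring on a ring A made by ordinary aromatic chemistry. Mechanistically it is one cycloaddition and two eliminations, against a cascade with no leaving-group ambiguity. Step count is probably about equal: shorter after the key step, longer before it.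

Alternative 3: The cut is at the ether bond O–B6 and at the B1–carboxyl bond, with no ring formed. Fluoride would release an aryne from silyl triflate A8. The potassium salt of phenol 8 would add at the aryne carbon meta to the methoxymethoxy group (B6), and the aryl anion left at B1 would be trapped by carbon dioxide to give acid A7.
- In favour: it is the most convergent plan and uses the same phenol 8. The ether bond forms at an unhindered, highly electrophilic carbon, which is equal to the chosen plan on the steric problem. Regiocontrol by the alkoxy group next to the aryne is as dependable as the ketene–ynol ether orientation, so the two are equal there. The B1 carbon arrives as the acid, so one deprotection of A7 gives the target; in end game and total step count this alternative is clearly better.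
- Against: the aryl anion at B1 is formed six atoms from the ring A methyl ester, and closure onto that ester to a xanthone is the established course for aryne adducts of salicylate esters. This unimolecular closure would have to be outrun by bimolecular capture of carbon dioxide. Carbon dioxide also carboxylates the phenoxide reversibly at oxygen and lowers its nucleophilicity, and any proton source gives the ether without the carboxyl group. A8 needs about four steps of its own.
- Comparison: structurally it joins two finished rings where the chosen plan constructs one. Mechanistically it depends on a kinetic competition at a free aryl anion with the substrate's own ester as internal competitor, whereas no event in the chosen cascade lets the ring A ester intervene. It would be shorter by three to four steps and is set aside only for that one competing closure.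

Key step: step 10

Remark on the chemistry: the structures of 12, 17 and 22 were checked atom by atom against the target and need no correction. The copper-catalysed coupling stops at bromoenol ether 11, so an elimination stage is written into step 7. Compounds 1, 9, 13 and 14 are assumed to be purchasable.

## Route

Step 1
Reactants: 1 4-chloro-3,5-dihydroxybenzoic acid
Product: 2 methyl 4-chloro-3,5-dihydroxybenzoate
Conditions: MeOH, H2SO4 (cat.), reflux
Reagents that add atoms: methanol, CO
Why: Fischer esterification; the phenols are inert to acid catalysis and the symmetric ester should be easy to purify.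

Step 2
Reactants: 2 methyl 4-chloro-3,5-dihydroxybenzoate
Product: 4 methyl 4-chloro-2-formyl-3,5-dihydroxybenzoate, via aryl iminium chloride 3 (not isolated)
Conditions: POCl3, DMF, 0 °C → rt; then H2O, 50 °C
Reagents that add atoms: N,N-dimethylformamide, CN(C)C=O; water, O
Why: Vilsmeier–Haack formylation; the two free ring positions are equivalent and each is ortho to one hydroxyl and para to the other, so only one isomer can form and the symmetry is broken without a statistical protection. Iminium 3 deactivates the ring against a second attack and is hydrolysed on aqueous work-up.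

Step 3
Reactants: 4 methyl 4-chloro-2-formyl-3,5-dihydroxybenzoate
Product: 5 methyl 4-chloro-2-formyl-3-hydroxy-5-(methoxymethoxy)benzoate
Conditions: MOMCl (1.05 equiv), i-Pr2NEt, CH2Cl2, 0 °C
Reagents that add atoms: chloromethyl methyl ether, COCCl
Why: Chemoselective phenol alkylation; the A5 hydroxyl is para to the aldehyde, more acidic and not hydrogen-bonded, while the A3 hydroxyl is held in a chelate with the formyl group, the selectivity familiar from 2,4-dihydroxybenzaldehydes.

Step 4
Reactants: 5 methyl 4-chloro-2-formyl-3-hydroxy-5-(methoxymethoxy)benzoate
Product: 6 methyl 4-chloro-2-formyl-3-methoxy-5-(methoxymethoxy)benzoate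
Conditions: MeI, K2CO3, DMF, 40 °C
Reagents that add atoms: iodomethane, CI
Why: Williamson ether synthesis on the one remaining phenol; the polar solvent breaks the chelate and no other nucleophilic site is present.

Step 5
Reactants: 6 methyl 4-chloro-2-formyl-3-methoxy-5-(methoxymethoxy)benzoate
Product: 8 methyl 4-chloro-2-hydroxy-3-methoxy-5-(methoxymethoxy)benzoate, via aryl formate 7 (not isolated)
Conditions: mCPBA, CH2Cl2, rt; then K2CO3 (cat.), MeOH, 0 °C
Reagents that add atoms: 3-chloroperoxybenzoic acid, OOC(=O)c1cccc(Cl)c1
Why: Baeyer–Villiger (Dakin-type) oxidation; the ring carbon should migrate in preference to hydrogen because it carries an ortho methoxy and a para acetal oxygen donor. Methanolysis of formate 7 frees the phenol while the methyl ester can only exchange with itself.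

Step 6
Reactants: 9 (tert-butyldimethylsilyloxy)acetaldehyde
Product: 10 tert-butyl[(3,3-dibromoprop-2-en-1-yl)oxy]dimethylsilane
Conditions: CBr4, PPh3, Zn dust, CH2Cl2, rt; then 9, 0 °C → rt
Reagents that add atoms: carbon tetrabromide, BrC(Br)(Br)Br
Why: Ramirez dibromoolefination (first stage of the Corey–Fuchs sequence); preforming the ylide with zinc avoids free Ph3PBr2 and so spares the silyl ether.

Step 7
Reactants: 8 methyl 4-chloro-2-hydroxy-3-methoxy-5-(methoxymethoxy)benzoate; 10 tert-butyl[(3,3-dibromoprop-2-en-1-yl)oxy]dimethylsilane
Product: 12 methyl 2-{[3-(tert-butyldimethylsilyloxy)prop-1-yn-1-yl]oxy}-4-chloro-3-methoxy-5-(methoxymethoxy)benzoate, via bromoenol ether 11 (not isolated)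
Conditions: CuI (10 mol %), 2,2′-bipyridine (20 mol %), K3PO4, PhMe, 110 °C; filter, concentrate; then KN(SiMe3)2, THF, −78 → −40 °C
Reagents that add atoms: none
Why: Copper-catalysed Ullmann-type vinylic C–O coupling of a phenol with a 1,1-dibromoalkene, which replaces the bromine trans to the alkyl group and leaves hydrogen and bromine anti in 11. Anti elimination of HBr with a hindered silylamide then gives the ynol ether; the alkoxide commonly used for this elimination is avoided because it would exchange the methyl ester. The slim vinylic electrophile is what allows a phenol with both ortho positions occupied to couple.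

Step 8
Reactants: 13 propyne; 14 trichloroacetyl chloride
Product: 16 4,4-dichloro-3-methylcyclobut-2-en-1-one, via dichloroketene 15 (not isolated)
Conditions: Zn–Cu couple, Et2O–DME, excess 13 (dry-ice condenser), slow addition of 14, 0 °C → rt
Reagents that add atoms: none
Why: [2+2] cycloaddition of dichloroketene, generated by zinc dechlorination of 14, with a terminal alkyne; the terminal alkyne carbon bonds to the ketene carbonyl carbon, so the methyl group ends at C3. Any 2,4-dichloro isomer formed by chlorine shift is reduced to the same product in step 9.

Step 9
Reactants: 16 4,4-dichloro-3-methylcyclobut-2-en-1-one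
Product: 17 3-methylcyclobut-2-en-1-one
Conditions: Zn dust, AcOH, TMEDA, EtOH, 0 °C → rt
Reagents that add atoms: none
Why: Reductive dechlorination of an α,α-dichloroketone with zinc in amine-buffered acetic acid; the buffer protects the acid-sensitive enone. The volatile product is best carried forward as a toluene solution.

Step 10
Reactants: 12 methyl 2-{[3-(tert-butyldimethylsilyloxy)prop-1-yn-1-yl]oxy}-4-chloro-3-methoxy-5-(methoxymethoxy)benzoate; 17 3-methylcyclobut-2-en-1-one
Product: 22 methyl 2-[2-(tert-butyldimethylsilyloxymethyl)-3-hydroxy-5-methylphenoxy]-4-chloro-3-methoxy-5-(methoxymethoxy)benzoate, via vinylketene 18 (not isolated), via vinylcyclobutenone adduct 19 (not isolated), via dienylketene 20 (not isolated), via cyclohexadienone tautomer 21 (not isolated)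
Conditions: 17 (1.5 equiv), PhMe, 80 °C then 110 °C (sealed tube); then K2CO3, MeOH, rt
Reagents that add atoms: none
Why: Danheiser benzannulation, here with an aryl alkynyl ether in place of the usual alkyl or silyl ynol ether. Four-electron electrocyclic opening of 17 near 80 °C gives vinylketene 18, whose ketene C=C adds in a [2+2] sense across the alkyne of 12 and closes a four-membered ring (19), forming the future B1–B2 and B5–B6 bonds. A second four-electron opening of 19, eased by the oxygen substituent on the ring, gives dienylketene 20, and ring B is closed by a thermal disrotatory six-electron electrocyclisation between the ketene carbon and the methylene terminus (B2–B3); enolisation of 21 to the phenol makes the sequence irreversible. No stereocentre survives, the single one in 19 being lost on ring opening. The selectivity needed is the orientation of the [2+2] addition: the alkyne carbon remote from oxygen is the nucleophilic one and bonds to the electrophilic ketene carbon, which places the silyloxymethyl carbon at B1 between the new hydroxyl and the aryloxy group; the opposite orientation has no electronic support. Ynol ether 12 has no alkyl C–H β to the ether oxygen, so the retro-ene fragmentation of alkyl ynol ethers is closed to it, and both ring A positions ortho to the oxygen are blocked, so it should tolerate the heating. Any 22 acylated on the new phenol by excess 18 is returned by the carbonate–methanol treatment, in which the methyl ester can only exchange with itself.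

Step 11
Reactants: 22 methyl 2-[2-(tert-butyldimethylsilyloxymethyl)-3-hydroxy-5-methylphenoxy]-4-chloro-3-methoxy-5-(methoxymethoxy)benzoate
Product: 23 methyl 4-chloro-2-[3-hydroxy-2-(hydroxymethyl)-5-methylphenoxy]-3-methoxy-5-(methoxymethoxy)benzoate
Conditions: Bu4NF, AcOH, THF, 0 °C → rt
Reagents that add atoms: none
Why: Fluoride-mediated desilylation, buffered so that no free phenoxide meets the methyl ester; fluoride is chosen over acid because the ortho-hydroxybenzyl carbon would solvolyse in acidic alcohol. Any silyl loss or migration already suffered in the basic work-up of step 10 converges on the same diol.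

Step 12
Reactants: 23 methyl 4-chloro-2-[3-hydroxy-2-(hydroxymethyl)-5-methylphenoxy]-3-methoxy-5-(methoxymethoxy)benzoate
Product: 24 methyl 4-chloro-2-(2-formyl-3-hydroxy-5-methylphenoxy)-3-methoxy-5-(methoxymethoxy)benzoate
Conditions: MnO2 (activated, excess), CH2Cl2, rt
Reagents that add atoms: none
Why: Chemoselective benzylic alcohol oxidation with activated MnO2, which stops at the aldehyde and is well established for ortho-hydroxybenzyl alcohols; the product is stabilised by the hydrogen bond between the B2 hydroxyl and the formyl group.

Step 13
Reactants: 24 methyl 4-chloro-2-(2-formyl-3-hydroxy-5-methylphenoxy)-3-methoxy-5-(methoxymethoxy)benzoate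
Product: 25 2-[3-chloro-2-methoxy-6-(methoxycarbonyl)-4-(methoxymethoxy)phenoxy]-6-hydroxy-4-methylbenzoic acid
Conditions: NaClO2, NaH2PO4, 2-methyl-2-butene (large excess), t-BuOH–THF–H2O, 0 °C → rt
Reagents that add atoms: NaClO2 (sodium chlorite), [Na+].[O-]Cl=O
Why: Lindgren–Pinnick oxidation; chlorous acid takes the aldehyde to the acid and the excess alkene traps HOCl before it can chlorinate ring B. Hydrogen peroxide is avoided as scavenger because an ortho-hydroxybenzaldehyde would undergo Dakin cleavage.

Step 14
Reactants: 25 2-[3-chloro-2-methoxy-6-(methoxycarbonyl)-4-(methoxymethoxy)phenoxy]-6-hydroxy-4-methylbenzoic acid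
Product: 26 2-[3-chloro-4-hydroxy-2-methoxy-6-(methoxycarbonyl)phenoxy]-6-hydroxy-4-methylbenzoic acid
Conditions: 3 M aq. HCl, THF, 45 °C
Reagents that add atoms: none
Why: Acid hydrolysis of the phenolic methoxymethyl acetal; water captures the methoxymethyl cation as formaldehyde and methanol so that it cannot alkylate ring B. With no alcohol as solvent the hindered free acid cannot be esterified, and the methyl ester is inert under these mild conditions.

## Compound list

1 | 4-chloro-3,5-dihydroxybenzoic acid | OC(=O)c1cc(O)c(Cl)c(O)c1 | starting material
2 | methyl 4-chloro-3,5-dihydroxybenzoate | COC(=O)c1cc(O)c(Cl)c(O)c1 | intermediate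
3 | N-{[3-chloro-2,4-dihydroxy-6-(methoxycarbonyl)phenyl]methylidene}-N-methylmethanaminium chloride | COC(=O)c1cc(O)c(Cl)c(O)c1C=[N+](C)C.[Cl-] | intermediate (not isolated)
4 | methyl 4-chloro-2-formyl-3,5-dihydroxybenzoate | COC(=O)c1cc(O)c(Cl)c(O)c1C=O | intermediate
5 | methyl 4-chloro-2-formyl-3-hydroxy-5-(methoxymethoxy)benzoate | COC(=O)c1cc(OCOC)c(Cl)c(O)c1C=O | intermediate
6 | methyl 4-chloro-2-formyl-3-methoxy-5-(methoxymethoxy)benzoate | COC(=O)c1cc(OCOC)c(Cl)c(OC)c1C=O | intermediate
7 | methyl 4-chloro-2-(formyloxy)-3-methoxy-5-(methoxymethoxy)benzoate | COC(=O)c1cc(OCOC)c(Cl)c(OC)c1OC=O | intermediate (not isolated)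
8 | methyl 4-chloro-2-hydroxy-3-methoxy-5-(methoxymethoxy)benzoate (ring A phenol) | COC(=O)c1cc(OCOC)c(Cl)c(OC)c1O | intermediate
9 | (tert-butyldimethylsilyloxy)acetaldehyde | CC(C)(C)[Si](C)(C)OCC=O | starting material
10 | tert-butyl[(3,3-dibromoprop-2-en-1-yl)oxy]dimethylsilane | CC(C)(C)[Si](C)(C)OCC=C(Br)Br | intermediate
11 | methyl 2-{[(1Z)-1-bromo-3-(tert-butyldimethylsilyloxy)prop-1-en-1-yl]oxy}-4-chloro-3-methoxy-5-(methoxymethoxy)benzoate (aryloxy trans to the silyloxymethyl group) | COC(=O)c1cc(OCOC)c(Cl)c(OC)c1O/C(Br)=C/CO[Si](C)(C)C(C)(C)C | intermediate (not isolated)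
12 | methyl 2-{[3-(tert-butyldimethylsilyloxy)prop-1-yn-1-yl]oxy}-4-chloro-3-methoxy-5-(methoxymethoxy)benzoate (ring A ynol ether) | COC(=O)c1cc(OCOC)c(Cl)c(OC)c1OC#CCO[Si](C)(C)C(C)(C)C | intermediate
13 | propyne | CC#C | starting material
14 | trichloroacetyl chloride | ClC(Cl)(Cl)C(Cl)=O | starting material
15 | dichloroketene | ClC(Cl)=C=O | intermediate (not isolated)
16 | 4,4-dichloro-3-methylcyclobut-2-en-1-one | CC1=CC(=O)C1(Cl)Cl | intermediate
17 | 3-methylcyclobut-2-en-1-one | CC1=CC(=O)C1 | intermediate
18 | 3-methylbuta-1,3-dien-1-one (isopropenylketene) | CC(=C)C=C=O | intermediate (not isolated)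
19 | methyl 2-{[2-(tert-butyldimethylsilyloxymethyl)-3-oxo-4-(prop-1-en-2-yl)cyclobut-1-en-1-yl]oxy}-4-chloro-3-methoxy-5-(methoxymethoxy)benzoate (racemic; the one stereocentre is transient) | COC(=O)c1cc(OCOC)c(Cl)c(OC)c1OC1=C(CO[Si](C)(C)C(C)(C)C)C(=O)C1C(C)=C | intermediate (not isolated)
20 | methyl 2-{[2-(tert-butyldimethylsilyloxymethyl)-5-methyl-1-oxohexa-1,3,5-trien-3-yl]oxy}-4-chloro-3-methoxy-5-(methoxymethoxy)benzoate (ketene-bearing carbon and isopropenyl group cis) | COC(=O)c1cc(OCOC)c(Cl)c(OC)c1O/C(=C/C(C)=C)C(CO[Si](C)(C)C(C)(C)C)=C=O | intermediate (not isolated)
21 | methyl 2-{[2-(tert-butyldimethylsilyloxymethyl)-5-methyl-3-oxocyclohexa-1,5-dien-1-yl]oxy}-4-chloro-3-methoxy-5-(methoxymethoxy)benzoate | COC(=O)c1cc(OCOC)c(Cl)c(OC)c1OC1=C(CO[Si](C)(C)C(C)(C)C)C(=O)CC(C)=C1 | intermediate (not isolated)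
22 | methyl 2-[2-(tert-butyldimethylsilyloxymethyl)-3-hydroxy-5-methylphenoxy]-4-chloro-3-methoxy-5-(methoxymethoxy)benzoate | COC(=O)c1cc(OCOC)c(Cl)c(OC)c1Oc1cc(C)cc(O)c1CO[Si](C)(C)C(C)(C)C | intermediate
23 | methyl 4-chloro-2-[3-hydroxy-2-(hydroxymethyl)-5-methylphenoxy]-3-methoxy-5-(methoxymethoxy)benzoate | COC(=O)c1cc(OCOC)c(Cl)c(OC)c1Oc1cc(C)cc(O)c1CO | intermediate
24 | methyl 4-chloro-2-(2-formyl-3-hydroxy-5-methylphenoxy)-3-methoxy-5-(methoxymethoxy)benzoate | COC(=O)c1cc(OCOC)c(Cl)c(OC)c1Oc1cc(C)cc(O)c1C=O | intermediate
25 | 2-[3-chloro-2-methoxy-6-(methoxycarbonyl)-4-(methoxymethoxy)phenoxy]-6-hydroxy-4-methylbenzoic acid | COC(=O)c1cc(OCOC)c(Cl)c(OC)c1Oc1cc(C)cc(O)c1C(=O)O | intermediate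
26 | 2-[3-chloro-4-hydroxy-2-methoxy-6-(methoxycarbonyl)phenoxy]-6-hydroxy-4-methylbenzoic acid | COC(=O)c1cc(O)c(Cl)c(OC)c1Oc1cc(C)cc(O)c1C(=O)O | target

## Step count and least certain steps

Total: 14 steps. Longest linear sequence: 11 steps (steps 1–5, 7, 10–14). Steps 6 and 8–9 are side branches.

**Step 10 (key step).** The most likely failure is slow capture of vinylketene 18. The aryloxy oxygen of 12 is a weaker donor than an alkoxy or silyloxy oxygen, so self-condensation of the ketene may win, and 12 may erode during long heating. The fallback generates the same vinylketene photochemically at room temperature (second-generation variant via Wolff rearrangement), so that only the last electrocyclic events need heat. It sets out from 12. Purchased 3-methylbut-3-en-2-one F1 would be trifluoroacetylated through its lithium enolate (LiN(SiMe3)2, CF3CO2CH2CF3, THF, −78 °C) to 1,1,1-trifluoro-5-methylhex-5-ene-2,4-dione F2. Detrifluoroacetylative diazo transfer (MsN3, Et3N, H2O, MeCN) would give 1-diazo-3-methylbut-3-en-2-one F3. Irradiating F3 with 12 in CH2Cl2 at room temperature should give adduct 19, and brief warming in toluene should complete the cascade; the fallback comes back to the route at 22. If the alkyne proves too poor a ketene acceptor under both regimes, the ether-forming fallback under step 7 bypasses the problem.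

**Step 7.** The likely failure is slow C–O coupling of the doubly ortho-substituted, chelated phenol, or a second substitution leading to a ketene acetal. The fallback abandons the ynol ether and forms the ether bond by nucleophilic aromatic substitution on a ring B fluoroaldehyde. It sets out from 8. Purchased 3-fluoro-5-methylphenol F4 would be protected (MOMCl, i-Pr2NEt) as 1-fluoro-3-(methoxymethoxy)-5-methylbenzene F5. Lithiation between fluorine and the acetal oxygen (n-BuLi, THF, −78 °C) and a DMF quench would give 2-fluoro-6-(methoxymethoxy)-4-methylbenzaldehyde F6. Phenol 8 and F6 with Cs2CO3 in DMSO at about 100 °C should give methyl 4-chloro-2-[2-formyl-3-(methoxymethoxy)-5-methylphenoxy]-3-methoxy-5-(methoxymethoxy)benzoate F7. Chlorite oxidation as in step 13 would give 2-[3-chloro-2-methoxy-6-(methoxycarbonyl)-4-(methoxymethoxy)phenoxy]-6-(methoxymethoxy)-4-methylbenzoic acid F8 (the same compound as A7). Aqueous HCl in THF would remove both acetals, so the fallback comes back to the route at 26.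

**Step 5.** The likely failure is hydrogen migration competing with aryl migration in the peracid adduct, because the aldehyde is flanked by an electron-withdrawing ester; this would give a carboxylic acid. The fallback changes the order of events and sets out from 5. Dakin oxidation of the ortho-hydroxy aldehyde (2 Na2CO3·3 H2O2, THF–H2O, rt) should give methyl 4-chloro-2,3-dihydroxy-5-(methoxymethoxy)benzoate F9. One equivalent of MeI with KHCO3 in DMF should then methylate the A3 hydroxyl selectively, since the A2 hydroxyl is chelated to the ester. The fallback comes back to the route at 8.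

**Step 13.** The likely failure is electrophilic chlorination of the electron-rich ring B at B3 or B5 by HOCl before the alkene scavenger intercepts it. The fallback deactivates the ring first and sets out from 24. Acetylation (Ac2O, Et3N, DMAP) would give methyl 2-[3-(acetyloxy)-2-formyl-5-methylphenoxy]-4-chloro-3-methoxy-5-(methoxymethoxy)benzoate F10. Chlorite oxidation would give 2-(acetyloxy)-6-[3-chloro-2-methoxy-6-(methoxycarbonyl)-4-(methoxymethoxy)phenoxy]-4-methylbenzoic acid F11. Mild methanolysis (K2CO3, MeOH, rt) would remove the acetate, and the fallback comes back to the route at 25.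

## Further compounds

F1 | step 10 | 3-methylbut-3-en-2-one (purchased) | CC(=C)C(C)=O
F2 | step 10 | 1,1,1-trifluoro-5-methylhex-5-ene-2,4-dione | C=C(C)C(=O)CC(=O)C(F)(F)F
F3 | step 10 | 1-diazo-3-methylbut-3-en-2-one | C=C(C)C(=O)C=[N+]=[N-]
F4 | step 7 | 3-fluoro-5-methylphenol (purchased) | Cc1cc(O)cc(F)c1
F5 | step 7 | 1-fluoro-3-(methoxymethoxy)-5-methylbenzene | COCOc1cc(C)cc(F)c1
F6 | step 7 | 2-fluoro-6-(methoxymethoxy)-4-methylbenzaldehyde | COCOc1cc(C)cc(F)c1C=O
F7 | step 7 | methyl 4-chloro-2-[2-formyl-3-(methoxymethoxy)-5-methylphenoxy]-3-methoxy-5-(methoxymethoxy)benzoate | COC(=O)c1cc(OCOC)c(Cl)c(OC)c1Oc1cc(C)cc(OCOC)c1C=O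
F8 | step 7 | 2-[3-chloro-2-methoxy-6-(methoxycarbonyl)-4-(methoxymethoxy)phenoxy]-6-(methoxymethoxy)-4-methylbenzoic acid | COC(=O)c1cc(OCOC)c(Cl)c(OC)c1Oc1cc(C)cc(OCOC)c1C(=O)O
F9 | step 5 | methyl 4-chloro-2,3-dihydroxy-5-(methoxymethoxy)benzoate | COC(=O)c1cc(OCOC)c(Cl)c(O)c1O
F10 | step 13 | methyl 2-[3-(acetyloxy)-2-formyl-5-methylphenoxy]-4-chloro-3-methoxy-5-(methoxymethoxy)benzoate | COC(=O)c1cc(OCOC)c(Cl)c(OC)c1Oc1cc(C)cc(OC(C)=O)c1C=O
F11 | step 13 | 2-(acetyloxy)-6-[3-chloro-2-methoxy-6-(methoxycarbonyl)-4-(methoxymethoxy)phenoxy]-4-methylbenzoic acid | COC(=O)c1cc(OCOC)c(Cl)c(OC)c1Oc1cc(C)cc(OC(C)=O)c1C(=O)O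
A1 | alternative 1 | tert-butyl 2-[3-chloro-2-methoxy-6-(methoxycarbonyl)-4-(methoxymethoxy)phenoxy]-4-methyl-6-(pivaloyloxy)benzoate | COC(=O)c1cc(OCOC)c(Cl)c(OC)c1Oc1cc(C)cc(OC(=O)C(C)(C)C)c1C(=O)OC(C)(C)C
A2 | alternative 1 | tert-butyl 6-methyl-2-oxo-4-(pivaloyloxy)-2H-pyran-3-carboxylate | CC1=CC(OC(=O)C(C)(C)C)=C(C(=O)OC(C)(C)C)C(=O)O1
A3 | alternative 1 | methyl 4-chloro-2-(ethynyloxy)-3-methoxy-5-(methoxymethoxy)benzoate | COC(=O)c1cc(OCOC)c(Cl)c(OC)c1OC#C
A4 | alternative 2 | tert-butyl 2-[3-chloro-4-hydroxy-2-methoxy-6-(methoxycarbonyl)phenoxy]-6-(methoxymethoxy)-4-methylbenzoate | COC(=O)c1cc(O)c(Cl)c(OC)c1Oc1cc(C)cc(OCOC)c1C(=O)OC(C)(C)C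
A5 | alternative 2 | tert-butyl 2-{[3-chloro-2,4-dimethoxy-4-(trimethylsilyloxy)buta-1,3-dien-1-yl]oxy}-6-(methoxymethoxy)-4-methylbenzoate (double-bond geometry left open) | COCOc1cc(C)cc(OC=C(OC)C(Cl)=C(OC)O[Si](C)(C)C)c1C(=O)OC(C)(C)C
A6 | alternative 2 | methyl (E)-3-nitroacrylate | COC(=O)/C=C/[N+](=O)[O-]
A7 | alternative 3 | 2-[3-chloro-2-methoxy-6-(methoxycarbonyl)-4-(methoxymethoxy)phenoxy]-6-(methoxymethoxy)-4-methylbenzoic acid | COC(=O)c1cc(OCOC)c(Cl)c(OC)c1Oc1cc(C)cc(OCOC)c1C(=O)O
A8 | alternative 3 | 3-(methoxymethoxy)-5-methyl-2-(trimethylsilyl)phenyl trifluoromethanesulfonate | COCOc1cc(C)cc(OS(=O)(=O)C(F)(F)F)c1[Si](C)(C)C
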